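**Retrosynthetic overview**

1. Target ⇐ its sodium salt carrying a 4'-O-benzyl group (debenzylation, protonation) ⇐ 4'-O-benzylhispidulin by sulfation of the 7-OH, the only phenol that is neither chelated (5-OH) nor protected.
2. 4'-O-Benzylhispidulin ⇐ 2'-hydroxychalcone by I2/DMSO oxidative cyclisation and MOM removal; the pyranone ring is the only ring made, and it is made last.
3. Chalcone ⇐ 2-hydroxy-5-methoxy-4,6-bis(MOM-oxy)acetophenone + 4-(benzyloxy)benzaldehyde by Claisen–Schmidt aldol condensation (key C–C bond = flavone C2–C3; both benzene rings are bought).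
4. Acetophenone ⇐ mirror-symmetric 4-methoxy-3,5-bis(MOM-oxy)phenol by O-benzylation, directed ortho-lithiation/acetylation and debenzylation; symmetry places the free OH para to OMe, which fixes 6-OMe rather than 8-OMe.
5. Phenol ⇐ methyl 3,5-dihydroxy-4-methoxybenzoate by MOM protection, ester → aldehyde, Baeyer–Villiger oxidation.

Assumption: the target has no stereocentre (nothing to resolve) and is delivered as the free hydrogen sulfate drawn, after being carried as its sodium salt; methyl 3,5-dihydroxy-4-methoxybenzoate 1 is taken as an inexpensive catalogue compound.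

**Route**

Step 1
Reactants: 1 methyl 3,5-dihydroxy-4-methoxybenzoate
Product: 2 methyl 4-methoxy-3,5-bis(methoxymethoxy)benzoate
Conditions: NaH (2.4 equiv), MOMCl (2.4 equiv), DMF, 0 °C → rt
Reagents that add atoms: chloromethyl methyl ether (MOMCl), COCCl
Why: Williamson-type O-alkylation of both phenoxides with MOMCl gives the bis-acetal, and the ester is inert to these conditions.

Step 2
Reactants: 2 methyl 4-methoxy-3,5-bis(methoxymethoxy)benzoate
Product: 3 [4-methoxy-3,5-bis(methoxymethoxy)phenyl]methanol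
Conditions: LiAlH4, THF, 0 °C; Fieser work-up
Reagents that add atoms: none
Why: LiAlH4 ester reduction gives the benzylic alcohol, and MOM acetals and aryl ethers are inert to hydride.

Step 3
Reactants: 3 [4-methoxy-3,5-bis(methoxymethoxy)phenyl]methanol
Product: 4 4-methoxy-3,5-bis(methoxymethoxy)benzaldehyde
Conditions: activated MnO2 (10 equiv), CH2Cl2, rt
Reagents that add atoms: none
Why: MnO2 oxidation of a benzylic alcohol stops at the aldehyde under neutral conditions that keep the MOM groups.

Step 4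
Reactants: 4 4-methoxy-3,5-bis(methoxymethoxy)benzaldehyde
Product: 6 4-methoxy-3,5-bis(methoxymethoxy)phenol, via aryl formate 5 (not isolated)
Conditions: mCPBA (1.3 equiv), CH2Cl2, 0 °C → rt; aq. Na2SO3/NaHCO3 wash; then Et3N (cat.), MeOH, rt
Reagents that add atoms: mCPBA, O=C(OO)c1cccc(Cl)c1
Why: Baeyer–Villiger oxidation of the electron-rich benzaldehyde proceeds with aryl migration to the formate, which base-catalysed methanolysis converts to the phenol.

Step 5
Reactants: 6 4-methoxy-3,5-bis(methoxymethoxy)phenol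
Product: 7 5-(benzyloxy)-2-methoxy-1,3-bis(methoxymethoxy)benzene
Conditions: BnBr, K2CO3, DMF, rt
Reagents that add atoms: benzyl bromide, BrCc1ccccc1
Why: Williamson ether synthesis installs a benzyl group that is orthogonal to MOM and tolerates the lithiation that follows.

Step 6
Reactants: 7 5-(benzyloxy)-2-methoxy-1,3-bis(methoxymethoxy)benzene
Product: 10 O-benzyl ketone 1-[2-(benzyloxy)-5-methoxy-4,6-bis(methoxymethoxy)phenyl]ethan-1-one, via aryllithium 8 (not isolated), via lithium hemiaminal alkoxide 9 (not isolated)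
Conditions: n-BuLi (1.2 equiv), TMEDA, THF, −20 → 0 °C; N-methoxy-N-methylacetamide (1.5 equiv), −78 °C → rt; aq. NH4Cl
Reagents that add atoms: N-methoxy-N-methylacetamide, CC(=O)N(C)OC
Why: Directed ortho-metalation can only occur at the two symmetry-equivalent ring C–H positions flanked by OMOM and OBn, and the Weinreb ketone synthesis stops at the methyl ketone through the chelated tetrahedral adduct.

Step 7
Reactants: 10 O-benzyl ketone 1-[2-(benzyloxy)-5-methoxy-4,6-bis(methoxymethoxy)phenyl]ethan-1-one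
Product: 11 1-[2-hydroxy-5-methoxy-4,6-bis(methoxymethoxy)phenyl]ethan-1-one
Conditions: H2 (1 atm), 10% Pd/C, EtOAc, rt
Reagents that add atoms: none
Why: Hydrogenolysis of the benzyl aryl ether frees the single phenol that will become the ring oxygen, while the MOM acetals and the hindered aryl ketone are untouched.

Step 8
Reactants: 11 1-[2-hydroxy-5-methoxy-4,6-bis(methoxymethoxy)phenyl]ethan-1-one; 12 4-(benzyloxy)benzaldehyde
Product: 14 (E)-3-[4-(benzyloxy)phenyl]-1-[2-hydroxy-5-methoxy-4,6-bis(methoxymethoxy)phenyl]prop-2-en-1-one, via racemic β-hydroxy ketone aldol adduct 13 (not isolated)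
Conditions: KOH (50% aq., excess), EtOH, rt, 24–48 h; cold dilute HCl to pH 6
Reagents that add atoms: none
Why: Claisen–Schmidt (crossed aldol) condensation of the ketone enolate with a non-enolisable aldehyde, followed by E1cB dehydration, gives the thermodynamically favoured E-enone and erases the stereocentre of the aldol adduct.

Step 9
Reactants: 14 (E)-3-[4-(benzyloxy)phenyl]-1-[2-hydroxy-5-methoxy-4,6-bis(methoxymethoxy)phenyl]prop-2-en-1-one
Product: 16 2-[4-(benzyloxy)phenyl]-5,7-dihydroxy-6-methoxy-4H-chromen-4-one, via bis-MOM flavone 15 (not isolated)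
Conditions: I2 (0.1 equiv), DMSO, 120 °C; aq. Na2S2O3 work-up; crude in 3 M HCl, MeOH–THF, 60 °C
Reagents that add atoms: none
Why: I2/DMSO oxidative cyclisation (oxa-Michael closure by the only free phenol, then iodination–dehydroiodination with DMSO as terminal oxidant) forms the pyranone with the methoxy group fixed at C-6, and acid-catalysed acetal methanolysis then removes both MOM groups while the benzyl ether survives.

Step 10
Reactants: 16 2-[4-(benzyloxy)phenyl]-5,7-dihydroxy-6-methoxy-4H-chromen-4-one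
Product: 18 sodium 2-[4-(benzyloxy)phenyl]-5-hydroxy-6-methoxy-4-oxo-4H-chromen-7-yl sulfate, via pyridinium sulfate salt 17 (not isolated)
Conditions: SO3·pyridine (3 equiv), pyridine, rt → 40 °C; aq. NaHCO3 to pH 8; Sephadex LH-20 (MeOH)
Reagents that add atoms: sulfur trioxide–pyridine complex, O=S(=O)([O-])[n+]1ccccc1; sodium hydrogencarbonate, [Na+].OC(=O)[O-]
Why: Phenol O-sulfation with an SO3–amine complex is confined to the 7-OH because the 5-OH is locked in a hydrogen bond to the C-4 carbonyl and the 4'-oxygen is benzylated.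

Step 11
Reactants: 18 sodium 2-[4-(benzyloxy)phenyl]-5-hydroxy-6-methoxy-4-oxo-4H-chromen-7-yl sulfate
Product: 20 hispidulin 7-sulfate (5-hydroxy-2-(4-hydroxyphenyl)-6-methoxy-4-oxo-4H-chromen-7-yl hydrogen sulfate), via sodium hispidulin 7-sulfate 19 (not isolated)
Conditions: H2 (1 atm), 10% Pd/C, MeOH–H2O, rt, stopped at full debenzylation; filter; 1.0 equiv aq. HCl, 0 °C; C18 desalting, lyophilise (store cold)
Reagents that add atoms: none
Why: Catalytic hydrogenolysis cleaves the benzyl aryl ether under neutral conditions that leave the aryl sulfate and, with monitoring, the flavone C2=C3 bond intact, and one equivalent of cold acid protonates the sulfate salt.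

**Compound list**

1 | methyl 3,5-dihydroxy-4-methoxybenzoate | COC(=O)c1cc(O)c(OC)c(O)c1 | starting material
2 | methyl 4-methoxy-3,5-bis(methoxymethoxy)benzoate | COC(=O)c1cc(OCOC)c(OC)c(OCOC)c1 | intermediate
3 | [4-methoxy-3,5-bis(methoxymethoxy)phenyl]methanol | OCc1cc(OCOC)c(OC)c(OCOC)c1 | intermediate
4 | 4-methoxy-3,5-bis(methoxymethoxy)benzaldehyde | O=Cc1cc(OCOC)c(OC)c(OCOC)c1 | intermediate
5 | 4-methoxy-3,5-bis(methoxymethoxy)phenyl formate (not isolated) | O=COc1cc(OCOC)c(OC)c(OCOC)c1 | intermediate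
6 | 4-methoxy-3,5-bis(methoxymethoxy)phenol | Oc1cc(OCOC)c(OC)c(OCOC)c1 | intermediate
7 | 5-(benzyloxy)-2-methoxy-1,3-bis(methoxymethoxy)benzene | COCOc1cc(OCc2ccccc2)cc(OCOC)c1OC | intermediate
8 | [2-(benzyloxy)-5-methoxy-4,6-bis(methoxymethoxy)phenyl]lithium (not isolated) | [Li]c1c(OCc2ccccc2)cc(OCOC)c(OC)c1OCOC | intermediate
9 | racemic lithium 1-[2-(benzyloxy)-5-methoxy-4,6-bis(methoxymethoxy)phenyl]-1-[methoxy(methyl)amino]ethan-1-olate (not isolated) | [Li+].CC([O-])(N(C)OC)c1c(OCc2ccccc2)cc(OCOC)c(OC)c1OCOC | intermediate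
10 | 1-[2-(benzyloxy)-5-methoxy-4,6-bis(methoxymethoxy)phenyl]ethan-1-one | CC(=O)c1c(OCc2ccccc2)cc(OCOC)c(OC)c1OCOC | intermediate
11 | 1-[2-hydroxy-5-methoxy-4,6-bis(methoxymethoxy)phenyl]ethan-1-one | CC(=O)c1c(O)cc(OCOC)c(OC)c1OCOC | intermediate
12 | 4-(benzyloxy)benzaldehyde | O=Cc1ccc(OCc2ccccc2)cc1 | starting material
13 | racemic 3-[4-(benzyloxy)phenyl]-3-hydroxy-1-[2-hydroxy-5-methoxy-4,6-bis(methoxymethoxy)phenyl]propan-1-one (not isolated) | COCOc1cc(O)c(C(=O)CC(O)c2ccc(OCc3ccccc3)cc2)c(OCOC)c1OC | intermediate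
14 | (E)-3-[4-(benzyloxy)phenyl]-1-[2-hydroxy-5-methoxy-4,6-bis(methoxymethoxy)phenyl]prop-2-en-1-one | COCOc1cc(O)c(C(=O)/C=C/c2ccc(OCc3ccccc3)cc2)c(OCOC)c1OC | intermediate
15 | 2-[4-(benzyloxy)phenyl]-6-methoxy-5,7-bis(methoxymethoxy)-4H-chromen-4-one (not isolated) | COCOc1cc2oc(-c3ccc(OCc4ccccc4)cc3)cc(=O)c2c(OCOC)c1OC | intermediate
16 | 2-[4-(benzyloxy)phenyl]-5,7-dihydroxy-6-methoxy-4H-chromen-4-one (4'-O-benzylhispidulin) | COc1c(O)cc2oc(-c3ccc(OCc4ccccc4)cc3)cc(=O)c2c1O | intermediate
17 | pyridinium 2-[4-(benzyloxy)phenyl]-5-hydroxy-6-methoxy-4-oxo-4H-chromen-7-yl sulfate (not isolated) | COc1c(OS(=O)(=O)[O-])cc2oc(-c3ccc(OCc4ccccc4)cc3)cc(=O)c2c1O.c1cc[nH+]cc1 | intermediate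
18 | sodium 2-[4-(benzyloxy)phenyl]-5-hydroxy-6-methoxy-4-oxo-4H-chromen-7-yl sulfate | COc1c(OS(=O)(=O)[O-])cc2oc(-c3ccc(OCc4ccccc4)cc3)cc(=O)c2c1O.[Na+] | intermediate
19 | sodium 5-hydroxy-2-(4-hydroxyphenyl)-6-methoxy-4-oxo-4H-chromen-7-yl sulfate (not isolated) | COc1c(OS(=O)(=O)[O-])cc2oc(-c3ccc(O)cc3)cc(=O)c2c1O.[Na+] | intermediate
20 | hispidulin 7-sulfate, 5-hydroxy-2-(4-hydroxyphenyl)-6-methoxy-4-oxo-4H-chromen-7-yl hydrogen sulfate | COc1c(OS(=O)(=O)O)cc2oc(-c3ccc(O)cc3)cc(=O)c2c1O | target

**Totals and risks**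

Total step count: 11. Longest linear sequence: 11 steps (1 → 20); aldehyde 12 is bought and enters at step 8.

Steps most likely to fail:

- **Step 6 (ortho-lithiation/acetylation).** The risks are competing benzylic deprotonation of the OBn group and enolisation of the Weinreb amide by the hindered aryllithium. The fallback sets out from phenol 6 and avoids organolithium chemistry and the benzyl group altogether. Magnesium-mediated ortho-formylation (MgCl2, Et3N, paraformaldehyde, MeCN, reflux), which needs no Brønsted or strong Lewis acid, gives 2-hydroxy-5-methoxy-4,6-bis(methoxymethoxy)benzaldehyde F1. Addition of MeMgBr (3 equiv, THF, 0 °C) gives racemic 1-[2-hydroxy-5-methoxy-4,6-bis(methoxymethoxy)phenyl]ethan-1-ol F2. MnO2 in CH2Cl2 oxidises this benzylic alcohol to ketone 11, where the route is rejoined.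

- **Step 9 (oxidative cyclisation).** HI formed in the flask could remove the MOM group ortho to the carbonyl before ring closure, which would allow closure to the 8-methoxy isomer; iodination of the electron-rich A ring is a second risk. The fallback sets out from chalcone 14 and separates ring closure from oxidation under non-acidic conditions. NaOAc in refluxing EtOH closes the ring by oxa-Michael addition to give racemic 2-[4-(benzyloxy)phenyl]-6-methoxy-5,7-bis(methoxymethoxy)chroman-4-one F3 with both MOM groups in place. DDQ in refluxing dioxane dehydrogenates it to flavone 15, now isolated, which is treated with HCl/MeOH as in step 9 to reach 16.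

- **Step 10 (sulfation).** The risks are incomplete or unselective sulfation and losses in purifying the very polar salt. The fallback sets out from 16 and carries the sulfate as a neutral diester. 2,2,2-Trichloroethyl chlorosulfate with Et3N and DMAP in THF gives the chromatographable 2-[4-(benzyloxy)phenyl]-5-hydroxy-6-methoxy-4-oxo-4H-chromen-7-yl 2,2,2-trichloroethyl sulfate F4. Pd/C with ammonium formate in MeOH then removes the trichloroethyl group and the benzyl ether in one operation to give ammonium hispidulin 7-sulfate F5. Cold acidification with one equivalent of HCl and C18 desalting, as in step 11, gives 20.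

**Further compounds**

F1 | step 6 | 2-hydroxy-5-methoxy-4,6-bis(methoxymethoxy)benzaldehyde | O=Cc1c(O)cc(OCOC)c(OC)c1OCOC
F2 | step 6 | racemic 1-[2-hydroxy-5-methoxy-4,6-bis(methoxymethoxy)phenyl]ethan-1-ol | CC(O)c1c(O)cc(OCOC)c(OC)c1OCOC
F3 | step 9 | racemic 2-[4-(benzyloxy)phenyl]-6-methoxy-5,7-bis(methoxymethoxy)chroman-4-one | COCOc1cc2OC(c3ccc(OCc4ccccc4)cc3)CC(=O)c2c(OCOC)c1OC
F4 | step 10 | 2-[4-(benzyloxy)phenyl]-5-hydroxy-6-methoxy-4-oxo-4H-chromen-7-yl 2,2,2-trichloroethyl sulfate | COc1c(OS(=O)(=O)OCC(Cl)(Cl)Cl)cc2oc(-c3ccc(OCc4ccccc4)cc3)cc(=O)c2c1O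
F5 | step 10 | ammonium 5-hydroxy-2-(4-hydroxyphenyl)-6-methoxy-4-oxo-4H-chromen-7-yl sulfate | COc1c(OS(=O)(=O)[O-])cc2oc(-c3ccc(O)cc3)cc(=O)c2c1O.[NH4+]
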